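**Assumptions:** Serpyllin (5‑hydroxy‑7,8,2',3',4'‑pentamethoxyflavone, C20H20O8) has no stereocentres, so the "single enantiomer" requirement does not apply. The only stereo‑element in the route is the E‑alkene of the chalcone, and it is consumed in Step 3. 1,2,3,5‑Tetramethoxybenzene is taken as commercially available; if not, it is one step from 3,4,5‑trimethoxyphenol with MeI/K2CO3.

## Retrosynthetic overview
1. 5‑OH ⇐ 5‑OMe: last‑step, carbonyl‑chelation‑directed mono‑demethylation of the hexamethoxyflavone.
2. Ring C (pyranone, O1–C2 bond) ⇐ oxidative cyclisation of a 2'‑hydroxychalcone.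
3. Chalcone Cα=Cβ ⇐ Claisen–Schmidt condensation of 2‑hydroxy‑3,4,6‑trimethoxyacetophenone with 2,3,4‑trimethoxybenzaldehyde.
4. Acetophenone ⇐ Friedel–Crafts acetylation with in situ ortho‑demethylation of 1,2,3,5‑tetramethoxybenzene, whose two free C–H positions are equivalent.
5. Ring order: rings A and B are bought intact, and ring C is the only ring formed.

## Route

**Step 1**
Reactants: **1**, 1,2,3,5‑tetramethoxybenzene; **2**, acetyl chloride
Product: **3**, 2'‑hydroxy‑3',4',6'‑trimethoxyacetophenone (1‑(2‑hydroxy‑3,4,6‑trimethoxyphenyl)ethanone)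
Conditions: AcCl (1.2 equiv), AlCl3 (2.5 equiv), Et2O, 0 °C → rt, 12–24 h; ice/2 M HCl work‑up; recrystallise or chromatograph
Reagents that add atoms: acetyl chloride, CC(=O)Cl
Why: Friedel–Crafts acylation can occur only at the equivalent C4/C6 positions, and the Al‑chelated ketone then loses the more crowded, out‑of‑plane ortho‑OMe (the one flanked by both acetyl and OMe), which gives the hydrogen‑bonded 2‑phenol that sets the 5,7,8‑pattern.

**Step 2**
Reactants: **3**; **4**, 2,3,4‑trimethoxybenzaldehyde
Product: **5**, (E)‑2'‑hydroxy‑2,3,4,3',4',6'‑hexamethoxychalcone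
Conditions: 50% aq. KOH, EtOH, rt, 24–48 h; acidify cold with dilute HCl to pH ~4 and filter
Reagents that add atoms: 2,3,4‑trimethoxybenzaldehyde, COc1ccc(C=O)c(OC)c1OC
Why: Claisen–Schmidt aldol condensation between the only enolisable partner (3) and a non‑enolisable aldehyde, followed by E1cB dehydration, gives the thermodynamic E‑enone, and any flavanone formed by ring closure converges to the same product in Step 3.

**Step 3**
Reactants: **5**
Product: **6**, 5,7,8,2',3',4'‑hexamethoxyflavone
Conditions: I2 (10 mol %), DMSO, 130 °C, 2–4 h; aq. Na2S2O3 quench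
Reagents that add atoms: none (net loss of 2 H)
Why: In this I2/DMSO oxidative cyclisation, oxa‑Michael closure of the 2'‑OH gives the flavanone, α‑iodination and HI elimination then aromatise ring C while DMSO re‑oxidises HI, and the aryl methyl ethers are inert under these conditions.

**Step 4**
Reactants: **6**
Product: **7**, serpyllin (5‑hydroxy‑7,8,2',3',4'‑pentamethoxyflavone)
Conditions: BCl3 (1.3–1.5 equiv, 1 M in CH2Cl2), CH2Cl2, −78 → 0 °C, 1–2 h; aq. NaOAc/MeOH or dilute HCl work‑up to hydrolyse the boron chelate
Reagents that add atoms: none (CH3 is lost as MeCl; H comes from work‑up)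
Why: In this chelation‑directed Lewis‑acid ether cleavage, BCl3 binds the C4 carbonyl and only the peri 5‑OMe can form the six‑membered boron chelate, so it is cleaved much faster than the other five OMe groups, and the low, non‑protic temperature avoids Wessely–Moser isomerisation to the 5,6,7‑isomer.

## Compound list
| No. | Name | SMILES | Role |
|---|---|---|---|
| 1 | 1,2,3,5‑tetramethoxybenzene | COc1cc(OC)c(OC)c(OC)c1 | starting material |
| 2 | acetyl chloride | CC(=O)Cl | starting material |
| 3 | 2'‑hydroxy‑3',4',6'‑trimethoxyacetophenone | CC(=O)c1c(O)c(OC)c(OC)cc1OC | intermediate |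
| 4 | 2,3,4‑trimethoxybenzaldehyde | COc1ccc(C=O)c(OC)c1OC | starting material |
| 5 | (E)‑2'‑hydroxy‑2,3,4,3',4',6'‑hexamethoxychalcone | COc1ccc(/C=C/C(=O)c2c(O)c(OC)c(OC)cc2OC)c(OC)c1OC | intermediate |
| 6 | 5,7,8,2',3',4'‑hexamethoxyflavone | COc1ccc(-c2cc(=O)c3c(OC)cc(OC)c(OC)c3o2)c(OC)c1OC | intermediate |
| 7 | serpyllin | COc1ccc(-c2cc(=O)c3c(O)cc(OC)c(OC)c3o2)c(OC)c1OC | target |

Formula trail: 1 C10H14O4 → 3 C11H14O5 → (+ 4 C10H12O4 − H2O) 5 C21H24O8 → 6 C21H22O8 → 7 C20H20O8.

## Summary
**Total steps:** 4. **Longest linear sequence:** 4.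

**Steps most likely to fail, with fallbacks**
1. **Step 4.** The risk is over‑demethylation at 8‑OMe or at the crowded 3'‑OMe.
   - Fallback: never place a methyl group on O‑5.
   - Fully ortho‑demethylate to 2,6‑dihydroxy‑3,4‑dimethoxyacetophenone and monobenzylate the less hindered 6‑OH.
   - Run the same chalcone and flavone sequence, then release the 5‑OH by hydrogenolysis (H2, Pd/C).
2. **Step 1.** The risks are loss of the wrong ortho‑OMe (2‑ versus 6‑) and double demethylation.
   - Fallback: introduce the C8 oxygen late.
   - Build 5‑hydroxy‑7,2',3',4'‑tetramethoxyflavone from commercial 2‑hydroxy‑4,6‑dimethoxyacetophenone.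
   - Hydroxylate C8, para to the 5‑OH, by Elbs persulfate oxidation.
   - Methylate the non‑chelated 8‑OH selectively with MeI (1 equiv)/K2CO3.
3. **Step 3.** The risks are stalling at the flavanone and iodination at C6 of the electron‑rich A ring.
   - Fallback: a redox‑neutral Baker–Venkataraman route that replaces Steps 2–3.
   - O‑Aroylate 3 with 2,3,4‑trimethoxybenzoyl chloride and shift the acyl group with KOH/pyridine to give the 1,3‑diketone.
   - Cyclodehydrate with H2SO4/AcOH to give 6.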